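**Compound numbers used throughout:** 1 methyl sinapate; 2 bromoacetaldehyde dimethyl acetal; 3 aryloxyacetaldehyde dimethyl acetal; 4 aryloxyacetaldehyde; 5 isopropenylmagnesium bromide; 6 racemic allylic alcohol (Claisen precursor); 7 3-methylbut-3-en-2-one; 8 1,3,3-trimethoxy-2-methylbutane; 9 2-methoxy-3-methylbuta-1,3-diene; 10 mixed ketal (not isolated); 11 allyl dienyl ether (not isolated); 12 dienone ester (Claisen product); 13 (R)-carbinol ester; 14 target.

## Analysis of the target

Target 14 is acyclic apart from one benzene ring. It is a sinapyl alcohol core: ring C1 carries the (E)-3-hydroxyprop-1-enyl arm (Cα=Cβ–Cγ), C3 and C5 carry methoxy groups, and the C4 oxygen is alkylated by a ten-carbon chain. The chain is numbered C1' (OCH2) to C8' (terminal =CH2), with methyl groups on C3' and C7'. The only stereocentre is C6', an (R)-configured secondary allylic carbinol between the isopropenyl unit (C7'=C8') and the C5' methylene; with no second stereocentre to relate to, it has to be set by a reagent or catalyst. Two alkenes carry geometry, the trisubstituted C2'=C3' (E) and the disubstituted Cα=Cβ (E). The sensitive groups are the cinnamyl alcohol (para to an alkoxy group, so it ionises easily in acid), the allylic C1'–O aryl ether (labile to acid, to zerovalent palladium and to strong heating) and the C6' allylic alcohol. The difficulty is a remote 1,5-relationship in an open chain between a geometrically defined trisubstituted alkene and a lone carbinol, together with two different allylic alcohols that must be told apart. The strategy rests on one feature: C2'=C3' is separated from C6' by exactly the two methylenes C4' and C5', and C6' bears an alkenyl group. With C6' at the ketone level, the array C6'(=O)–C5'–C4'–C3'=C2' is a γ,δ-unsaturated ketone, the retron of a Claisen rearrangement that forms C4'–C5'.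

## Retrosynthetic reasoning

**14 to 13.** No skeletal bond is cut; Cγ is taken back from the alcohol to the methyl ester. The cinnamyl alcohol is the most acid-labile group of 14 and the route contains acidic and hot steps, whereas a cinnamate is inert to both. The forward step has to reduce a conjugated ester in 1,2-fashion next to a free C6' hydroxyl without touching the allyl aryl ether.

**13 to 12.** The C6'–H bond is removed, which takes the only stereocentre back to a prochiral ketone. This places the stereochemical problem on a single catalyst-controlled reduction at the end, and it gives a precursor, 12, that holds no stereocentre at all. The forward reaction must distinguish the isopropenyl group from the C5' chain on the two sides of the carbonyl group.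

**12 to 6 and 9.** The C4'–C5' bond is cut by reversing a [3,3] shift: 12 unfolds into allyl dienyl ether 11, which comes from mixed ketal 10, and 10 comes from allylic alcohol 6 and diene 9. This bond is chosen because its formation fixes the geometry of C2'=C3' and delivers C6' as a ketone in the same event, and because it divides the chain into two five-carbon pieces. The forward reaction has to give the E alkene and has to tolerate the cinnamate and the aryl ether.

**6 to 4 and 5.** The bond between the carbinol carbon and the isopropenyl carbon of 6 is cut; these two atoms become C2' and C3' of 12. Because the carbinol centre of 6 is destroyed in the rearrangement, racemic 6 is sufficient and a plain addition of 5 to aldehyde 4 is enough. The forward reaction needs chemoselectivity for the aldehyde over the conjugated ester.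

**4 to 3 to 1 and 2.** The O–C1' bond is cut. Phenol 1 already contains the whole aryl–propenoate skeleton with the E alkene in place, and 2 supplies C1' and C2' with C2' masked at the aldehyde level. The forward steps are alkylation of a hindered but acidic phenol, then unmasking of the acetal.

**9 to 8 to 7.** Diene 9 is traced to β-methoxy ketal 8 by twofold loss of the alcohol component, and 8 to enone 7 by conjugate addition and ketalisation. This is the point where a plain ketalisation of 7 cannot be relied on, so the β-alkoxy ketal is made on purpose.

## Alternatives that were turned down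

**Alternative 1:** The chain is cut at C1'–C2' and at the C3'–CH3 bond, so that the trisubstituted alkene comes from carbometalation of a terminal alkyne, (R)-tert-butyldimethyl[(2-methylhept-1-en-6-yn-3-yl)oxy]silane A2.
- Forward key step: Me3Al with catalytic Cp2ZrCl2 would add methyl and aluminium syn across the triple bond of A2. The alkenylalane, converted into its ate complex with nBuLi, would be hydroxymethylated with paraformaldehyde to give (R,E)-6-(tert-butyldimethylsilyloxy)-3,7-dimethylocta-2,7-dien-1-ol A1. A1 would be joined to 1 by Mitsunobu etherification, desilylated to 13 and reduced.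
- For: syn-carbometalation is stereospecific, so on the geometry of C2'=C3' this route is at least as strong as a Claisen rearrangement, whose E selectivity rests on an energy gap between two chair arrangements. The stereocentre would be set and checked on a small fragment.
- Against: A2 already contains the C6' carbinol, so the same enantioselective problem has to be solved first, on a seven-carbon enynol and with a silyl group put on and taken off. The 1,1-disubstituted alkene and the allylic silyl ether oxygen of A2 are both sites where excess Me3Al can interfere. The count is about four steps to A2, then carboalumination, coupling, desilylation and ester reduction.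
- Comparison: the chosen route needs no protecting group, builds the chain on the arene from two five-carbon units and is shorter. It accepts an E selectivity that is high by design and not absolute.

**Alternative 2:** The C6'–O bond is traced to an oxirane across C6'–C7', so the chain is taken from the geranyl skeleton.
- Forward: O-geranylation of 1 gives the geranyl ether A5, methyl (E)-3-[4-[(E)-3,7-dimethylocta-2,6-dienyloxy]-3,5-dimethoxyphenyl]acrylate. Allylic oxidation with SeO2/tBuOOH gives its (E)-8'-hydroxy derivative A4. The key step is epoxidation of A4 with Ti(OiPr)4, D-(−)-diethyl tartrate and tBuOOH to the (6'R,7'R)-6',7'-epoxy-8'-hydroxygeranyl ether A3. Activation of the C8' hydroxyl and reductive opening of the oxirane (for instance via the iodide with zinc) would transpose the allylic system and give 13 with the C6'–O bond intact.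
- For: all ten chain carbons and the E geometry of C2'=C3' are bought. Epoxidation of an E-trisubstituted primary allylic alcohol is among the most dependable enantioselective reactions, so on the reliability of the stereocentre this route is stronger than a catalyst-controlled reduction of an isopropenyl ketone. The step count is about the same.
- Against: the selenium oxidation of A5 has to pick the E-methyl of the terminal prenyl unit while C1', C4' and C5' are also allylic and C1' is further activated by the aryl ether oxygen. This type of oxidation tends to stop short and to run on to the aldehyde. The transposition adds two stoichiometric redox steps late, one with a reducing metal next to the allyl aryl ether and the cinnamate.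
- Comparison: the chosen route concentrates its risk in one thermal step and avoids selenium and late redox shuffling. In exchange it gives up the certainty of the epoxidation.

**Alternative 3:** The bond between ring carbon C1 and Cα is cut.
- Forward key step: the aryl bromide A7, (3R,6E)-8-(4-bromo-2,6-dimethoxyphenoxy)-2,6-dimethylocta-1,6-dien-3-ol, would be coupled with the (E)-alkenyl pinacol boronate A8 under PdCl2(dppf) and aqueous K2CO3. This gives the tert-butyldimethylsilyl ether A6 of the target, and fluoride would then release 14.
- For: the coupling retains alkene geometry, so on Cα=Cβ it is as good as starting from 1. The acid-labile cinnamyl alcohol appears only at the very end, with no hydride reduction next to the free C6' hydroxyl.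
- Against: the C–C bond it makes is one that 1 supplies ready-made, so the real difficulty (C2'=C3' geometry, C6' configuration) is untouched and A7 still needs one of the other chain syntheses. The allylic C1'–O aryl ether of A7 and A6 is itself a substrate for zerovalent palladium, because a 2,6-dimethoxyphenoxide is a competent leaving group for π-allyl formation. Chain loss or allylic scrambling would therefore compete with oxidative addition into an electron-rich aryl bromide. It also adds a boronate synthesis, a coupling and a desilylation.
- Comparison: it is longer and solves an easier problem. The chosen route gets the same end-game safety by carrying Cγ as a methyl ester.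

Key step: step 6

Assumption: in acidic methanol, enone 7 is taken to add methanol at C4 as well as at the carbonyl group, so diene 9 is drawn from the β-methoxy ketal 8 (any simple ketal formed alongside cracks to the same diene); 1 and 2 are taken as catalogue chemicals.

## Route

**Step 1**
Reactants: 1 methyl sinapate [methyl (E)-3-(4-hydroxy-3,5-dimethoxyphenyl)acrylate]; 2 bromoacetaldehyde dimethyl acetal (2-bromo-1,1-dimethoxyethane)
Product: 3 methyl (E)-3-[4-(2,2-dimethoxyethoxy)-3,5-dimethoxyphenyl]acrylate
Conditions: Cs2CO3, KI (cat.), DMF, 100 °C
Reagents that add atoms: none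
Why: Williamson ether synthesis; the caesium phenoxide of the acidic, doubly ortho-substituted phenol displaces the primary bromide (iodide catalysis offsets the sluggish β-dialkoxy halide), and the ester, the cinnamate alkene and the acetal are stable to carbonate.

**Step 2**
Reactants: 3 methyl (E)-3-[4-(2,2-dimethoxyethoxy)-3,5-dimethoxyphenyl]acrylate
Product: 4 methyl (E)-3-[3,5-dimethoxy-4-(2-oxoethoxy)phenyl]acrylate
Conditions: CF3CO2H–H2O (1:1), CHCl3, 0 °C → rt; azeotropic drying with toluene
Reagents that add atoms: water, O
Why: Acid-catalysed acetal hydrolysis through the oxocarbenium ion; both ring positions ortho to the ether oxygen carry methoxy groups, so the usual cyclisation of aryloxyacetaldehydes onto the ring cannot occur, and the methyl ester survives brief aqueous acid at room temperature.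

**Step 3**
Reactants: 4 methyl (E)-3-[3,5-dimethoxy-4-(2-oxoethoxy)phenyl]acrylate; 5 isopropenylmagnesium bromide
Product: 6 racemic methyl (E)-3-[4-(2-hydroxy-3-methylbut-3-enyloxy)-3,5-dimethoxyphenyl]acrylate
Conditions: 5 (1.05 equiv), THF, −78 °C; aq. NH4Cl
Reagents that add atoms: none
Why: Grignard 1,2-addition; at −78 °C the aldehyde is far more electrophilic than the conjugated ester, so one equivalent of 5 should be taken up by the aldehyde alone. The new carbinol centre is formed without control, which is immaterial because it is destroyed in step 6.

**Step 4**
Reactants: 7 3-methylbut-3-en-2-one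
Product: 8 racemic 1,3,3-trimethoxy-2-methylbutane
Conditions: MeOH, HC(OMe)3, TsOH·H2O (cat.), 0 °C → rt; NaOMe quench; distillation
Reagents that add atoms: methanol, CO; trimethyl orthoformate, COC(OC)OC
Why: Acid-catalysed conjugate addition of methanol to the enone and ketalisation of the resulting β-methoxy ketone, driven by the orthoformate as water scavenger; this is the reaction type by which simple vinyl ketones are converted into β-methoxy dimethyl ketals.

**Step 5**
Reactants: 8 racemic 1,3,3-trimethoxy-2-methylbutane
Product: 9 2-methoxy-3-methylbuta-1,3-diene
Conditions: KHSO4 (cat.), hydroquinone (trace), 150–160 °C, product distilled out; aq. K2CO3 wash, redistillation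
Reagents that add atoms: none
Why: Acid-catalysed cracking of a β-alkoxy ketal to a 2-alkoxy-1,3-diene: loss of methanol from the ketal and vinylogous loss of the β-methoxy group lead to the 2-methoxyallyl cation, which can lose a proton only from the C1 methyl group, so a single diene results. Distillation of the volatile products pulls the equilibria forward.

**Step 6**
Reactants: 6 racemic methyl (E)-3-[4-(2-hydroxy-3-methylbut-3-enyloxy)-3,5-dimethoxyphenyl]acrylate; 9 2-methoxy-3-methylbuta-1,3-diene
Product: 12 methyl (E)-3-[4-[(E)-3,7-dimethyl-6-oxoocta-2,7-dienyloxy]-3,5-dimethoxyphenyl]acrylate, via mixed methyl ketal 10 (not isolated), via allyl dienyl ether 11 (not isolated)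
Conditions: 9 (4 equiv), 2,4-dinitrophenol (0.1 equiv), hydroquinone (trace), toluene, sealed tube, 110 °C
Reagents that add atoms: none
Why: 2,4-Dinitrophenol protonates C1 of 9, the carbinol oxygen of 6 adds to the resulting 2-methoxyallyl cation at its oxygen-bearing carbon to give mixed ketal 10, and loss of methanol (only the ketal methyl group can give up a proton) gives allyl dienyl ether 11. A concerted [3,3]-sigmatropic shift of 11 then joins the enol ether CH2 (C5') to the terminal CH2 of the methallyl unit (C4'), breaks the C2'–O bond and leaves the C6' ketone and the C2'=C3' alkene; formation of the carbonyl group makes it irreversible. The closest known reaction type is the Claisen rearrangement of secondary 2-methylallylic alcohols with 2-alkoxy-1,3-dienes or their ketals, the iterative way to E-trisubstituted polyprenoid chains. No ring is closed and no stereocentre is made; the carbinol centre of 6 becomes sp2, which is why the racemate serves. The selectivity that matters is E geometry at C2'=C3': in the chair transition state the aryloxymethyl group on the carbinol carbon sits equatorial, because the axial position would bring it into a 1,3-diaxial contact with the isopropenyl group on the oxygen-bearing vinyl carbon. The weak acid is chosen so that the allylic C1'–O aryl ether of 12 is not ionised, and both ring positions ortho to that oxygen carry methoxy groups, so an aromatic Claisen shift of 12 has no free terminus at 110 °C.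

**Step 7**
Reactants: 12 methyl (E)-3-[4-[(E)-3,7-dimethyl-6-oxoocta-2,7-dienyloxy]-3,5-dimethoxyphenyl]acrylate
Product: 13 methyl (E)-3-[4-[(2E,6R)-6-hydroxy-3,7-dimethylocta-2,7-dienyloxy]-3,5-dimethoxyphenyl]acrylate
Conditions: (S)-1-methyl-3,3-diphenyltetrahydro-1H,3H-pyrrolo[1,2-c][1,3,2]oxazaborole (0.2 equiv), catecholborane (1.8 equiv), toluene, −78 °C; MeOH quench, aq. Na2CO3 wash
Reagents that add atoms: none
Why: Corey–Bakshi–Shibata reduction; the ketone binds to the ring boron with its larger, α-branched sp2 isopropenyl group turned away from the B-methyl group, and hydride is delivered within the complex from the nitrogen-bound borane. This is the same sense that gives (R)-1-arylethanols with the (S)-catalyst, and since isopropenyl outranks C5' it corresponds to 6'R. Catecholborane at −78 °C should leave the three alkenes and the ester alone.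

**Step 8**
Reactants: 13 methyl (E)-3-[4-[(2E,6R)-6-hydroxy-3,7-dimethylocta-2,7-dienyloxy]-3,5-dimethoxyphenyl]acrylate
Product: 14 (E)-3-[4-[(2E,6R)-6-hydroxy-3,7-dimethylocta-2,7-dienyloxy]-3,5-dimethoxyphenyl]prop-2-en-1-ol
Conditions: iBu2AlH (3.5 equiv), CH2Cl2, −78 → 0 °C; aq. potassium sodium tartrate
Reagents that add atoms: none
Why: 1,2-Reduction of an α,β-unsaturated ester to the allylic alcohol by iBu2AlH; the first equivalent is consumed by the C6' hydroxyl, whose configuration is not touched by hydride or by the neutral tartrate work-up. The neutral work-up also avoids ionising the electron-rich cinnamyl alcohol.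

## Compound list

1 | methyl sinapate, methyl (E)-3-(4-hydroxy-3,5-dimethoxyphenyl)acrylate | COC(=O)/C=C/c1cc(OC)c(O)c(OC)c1 | starting material
2 | bromoacetaldehyde dimethyl acetal (2-bromo-1,1-dimethoxyethane) | COC(CBr)OC | starting material
3 | methyl (E)-3-[4-(2,2-dimethoxyethoxy)-3,5-dimethoxyphenyl]acrylate | COC(COc1c(OC)cc(/C=C/C(=O)OC)cc1OC)OC | intermediate
4 | methyl (E)-3-[3,5-dimethoxy-4-(2-oxoethoxy)phenyl]acrylate | O=CCOc1c(OC)cc(/C=C/C(=O)OC)cc1OC | intermediate
5 | isopropenylmagnesium bromide | C=C(C)[Mg]Br | starting material
6 | racemic methyl (E)-3-[4-(2-hydroxy-3-methylbut-3-enyloxy)-3,5-dimethoxyphenyl]acrylate | C=C(C)C(O)COc1c(OC)cc(/C=C/C(=O)OC)cc1OC | intermediate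
7 | 3-methylbut-3-en-2-one | C=C(C)C(C)=O | starting material
8 | racemic 1,3,3-trimethoxy-2-methylbutane | COCC(C)C(C)(OC)OC | intermediate
9 | 2-methoxy-3-methylbuta-1,3-diene | C=C(C)C(=C)OC | intermediate
10 | methyl (E)-3-[4-[2-[(2-methoxy-3-methylbut-3-en-2-yl)oxy]-3-methylbut-3-enyloxy]-3,5-dimethoxyphenyl]acrylate, mixture of diastereomers, not isolated | C=C(C)C(C)(OC)OC(COc1c(OC)cc(/C=C/C(=O)OC)cc1OC)C(C)=C | intermediate
11 | racemic methyl (E)-3-[3,5-dimethoxy-4-[3-methyl-2-[(3-methylbuta-1,3-dien-2-yl)oxy]but-3-enyloxy]phenyl]acrylate, not isolated | C=C(C)C(=C)OC(COc1c(OC)cc(/C=C/C(=O)OC)cc1OC)C(C)=C | intermediate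
12 | methyl (E)-3-[4-[(E)-3,7-dimethyl-6-oxoocta-2,7-dienyloxy]-3,5-dimethoxyphenyl]acrylate | C=C(C)C(=O)CC/C(C)=C/COc1c(OC)cc(/C=C/C(=O)OC)cc1OC | intermediate
13 | methyl (E)-3-[4-[(2E,6R)-6-hydroxy-3,7-dimethylocta-2,7-dienyloxy]-3,5-dimethoxyphenyl]acrylate | C=C(C)[C@H](O)CC/C(C)=C/COc1c(OC)cc(/C=C/C(=O)OC)cc1OC | intermediate
14 | (E)-3-[4-[(2E,6R)-6-hydroxy-3,7-dimethylocta-2,7-dienyloxy]-3,5-dimethoxyphenyl]prop-2-en-1-ol | C=C(C)[C@H](O)CC/C(C)=C/COc1c(OC)cc(/C=C/CO)cc1OC | target

## Step count and least certain steps

Total step count: 8. Longest linear sequence: 6 steps (steps 1, 2, 3, 6, 7, 8 from 1); the diene branch (steps 4 and 5) joins at step 6.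

**Step 6 (key step).**
- Risks: the exchange and elimination may stall at the mixed ketal stage. The acid may ionise the newly formed allylic C1'–O aryl ether, with loss of the chain. The excess electron-rich diene may undergo cycloaddition with the newly formed isopropenyl ketone or with the cinnamate, and the enone may polymerise. A boat transition state may erode the E selectivity.
- Fallback (sets out from 6, returns at 12): the chloro ketal variant of the same rearrangement. The chloro ketal 3-chloro-2,2-dimethoxy-3-methylbutane F1 (made by ketalising the commercially available α-chloro ketone with trimethyl orthoformate) is heated with 6 and 2,4-dinitrophenol at 110 °C. F1 is not a diene and its rearrangement product is not a dienophile, so the cycloaddition and polymerisation channels are closed. The product is the α-chloro ketone methyl (E)-3-[4-[(E)-7-chloro-3,7-dimethyl-6-oxooct-2-enyloxy]-3,5-dimethoxyphenyl]acrylate F2. Dehydrochlorination of F2 with LiBr/Li2CO3 in DMF can take a proton only from the two methyl groups on the chlorine-bearing carbon and gives 12.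

**Step 7.**
- Risks: steric differentiation between the isopropenyl group and the primary C5' chain may be insufficient, which lowers the enantioselectivity. Uncatalysed background reduction would do the same.
- Fallback (sets out from 12, returns at 13): reduction with NaBH4/CeCl3·7H2O in MeOH gives the racemic carbinol methyl (E)-3-[4-[(E)-6-hydroxy-3,7-dimethylocta-2,7-dienyloxy]-3,5-dimethoxyphenyl]acrylate F3. Sharpless kinetic resolution of F3 with Ti(OiPr)4, L-(+)-diisopropyl tartrate and tBuOOH (0.6 equiv) in CH2Cl2 at −20 °C should epoxidise the (S)-enantiomer to the erythro epoxy alcohol methyl (E)-3-[4-[(2E,6S)-6-hydroxy-3-methyl-6-[(2R)-2-methyloxiran-2-yl]hex-2-enyloxy]-3,5-dimethoxyphenyl]acrylate F4 and leave the (R)-enantiomer, which is 13, to be separated by chromatography. The cost is that at most half of the material is carried on.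

**Step 3.**
- Risks: the α-aryloxy aldehyde may form a hydrate or oligomers, which spoils the stoichiometry. It may be enolised by the Grignard reagent. The Grignard reagent may also add to the cinnamate.
- Fallback (sets out from 1, returns at 6): alkylation of 1 with 2-chloro-N-methoxy-N-methylacetamide (K2CO3, DMF) gives the Weinreb amide methyl (E)-3-[3,5-dimethoxy-4-[2-[methoxy(methyl)amino]-2-oxoethoxy]phenyl]acrylate F5. Addition of 5 at −40 °C stops at the chelated tetrahedral adduct and releases, on quenching, the enone methyl (E)-3-[3,5-dimethoxy-4-(3-methyl-2-oxobut-3-enyloxy)phenyl]acrylate F6. 1,2-Reduction of F6 with NaBH4/CeCl3·7H2O gives 6, and no free aldehyde is handled.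

**Step 5.**
- Risks: acid-induced polymerisation or hydrolysis of the volatile diene in the still, and incomplete second elimination.
- Fallback (sets out from 7, returns at 10): aprotic ketalisation of 7 with Me3SiOMe and catalytic Me3SiOTf in CH2Cl2 at −78 °C, where no free methanol is present to add in conjugate fashion, gives the olefinic ketal 3,3-dimethoxy-2-methylbut-1-ene F7. Heating F7 with 6 and 2,4-dinitrophenol exchanges one methoxy group for the allylic alkoxide and gives mixed ketal 10 directly, from which step 6 continues without the free diene ever being isolated.

## Further compounds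

F1 | step 6 | 3-chloro-2,2-dimethoxy-3-methylbutane | COC(C)(OC)C(C)(C)Cl
F2 | step 6 | methyl (E)-3-[4-[(E)-7-chloro-3,7-dimethyl-6-oxooct-2-enyloxy]-3,5-dimethoxyphenyl]acrylate | CC(C)(Cl)C(=O)CC/C(C)=C/COc1c(OC)cc(/C=C/C(=O)OC)cc1OC
F3 | step 7 | racemic methyl (E)-3-[4-[(E)-6-hydroxy-3,7-dimethylocta-2,7-dienyloxy]-3,5-dimethoxyphenyl]acrylate | C=C(C)C(O)CC/C(C)=C/COc1c(OC)cc(/C=C/C(=O)OC)cc1OC
F4 | step 7 | methyl (E)-3-[4-[(2E,6S)-6-hydroxy-3-methyl-6-[(2R)-2-methyloxiran-2-yl]hex-2-enyloxy]-3,5-dimethoxyphenyl]acrylate | C[C@@]1(CO1)[C@@H](O)CC/C(C)=C/COc2c(OC)cc(/C=C/C(=O)OC)cc2OC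
F5 | step 3 | methyl (E)-3-[3,5-dimethoxy-4-[2-[methoxy(methyl)amino]-2-oxoethoxy]phenyl]acrylate | CON(C)C(=O)COc1c(OC)cc(/C=C/C(=O)OC)cc1OC
F6 | step 3 | methyl (E)-3-[3,5-dimethoxy-4-(3-methyl-2-oxobut-3-enyloxy)phenyl]acrylate | C=C(C)C(=O)COc1c(OC)cc(/C=C/C(=O)OC)cc1OC
F7 | step 5 | 3,3-dimethoxy-2-methylbut-1-ene | C=C(C)C(C)(OC)OC
A1 | alternative 1 | (R,E)-6-(tert-butyldimethylsilyloxy)-3,7-dimethylocta-2,7-dien-1-ol | C=C(C)[C@H](O[Si](C)(C)C(C)(C)C)CC/C(C)=C/CO
A2 | alternative 1 | (R)-tert-butyldimethyl[(2-methylhept-1-en-6-yn-3-yl)oxy]silane | C=C(C)[C@H](O[Si](C)(C)C(C)(C)C)CCC#C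
A3 | alternative 2 | methyl (E)-3-[4-[(E)-5-[(2R,3R)-3-(hydroxymethyl)-3-methyloxiran-2-yl]-3-methylpent-2-enyloxy]-3,5-dimethoxyphenyl]acrylate | OC[C@@]1(C)O[C@@H]1CC/C(C)=C/COc2c(OC)cc(/C=C/C(=O)OC)cc2OC
A4 | alternative 2 | methyl (E)-3-[4-[(2E,6E)-8-hydroxy-3,7-dimethylocta-2,6-dienyloxy]-3,5-dimethoxyphenyl]acrylate | OC/C(C)=C/CC/C(C)=C/COc1c(OC)cc(/C=C/C(=O)OC)cc1OC
A5 | alternative 2 | methyl (E)-3-[4-[(E)-3,7-dimethylocta-2,6-dienyloxy]-3,5-dimethoxyphenyl]acrylate | CC(C)=CCC/C(C)=C/COc1c(OC)cc(/C=C/C(=O)OC)cc1OC
A6 | alternative 3 | (3R,6E)-8-[4-[(E)-3-(tert-butyldimethylsilyloxy)prop-1-enyl]-2,6-dimethoxyphenoxy]-2,6-dimethylocta-1,6-dien-3-ol | C=C(C)[C@H](O)CC/C(C)=C/COc1c(OC)cc(/C=C/CO[Si](C)(C)C(C)(C)C)cc1OC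
A7 | alternative 3 | (3R,6E)-8-(4-bromo-2,6-dimethoxyphenoxy)-2,6-dimethylocta-1,6-dien-3-ol | C=C(C)[C@H](O)CC/C(C)=C/COc1c(OC)cc(Br)cc1OC
A8 | alternative 3 | (E)-tert-butyldimethyl[3-(4,4,5,5-tetramethyl-1,3,2-dioxaborolan-2-yl)allyloxy]silane | CC(C)(C)[Si](C)(C)OC/C=C/B1OC(C)(C)C(C)(C)O1
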